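## Retrosynthetic overview

1. Caraganin C is cut across C4–C3 and O1–C2 into a styryl ortho-quinone methide and an (E)-1,3-diarylpropene, two C6–C3–C6 units joined by one oxa-[4+2] cycloaddition as in the presumed dimerisation. A chiral phosphoric acid sets all three stereocentres in this step, with every phenol left free.
2. The ortho-quinone methide comes from acid ionisation of a diarylallyl alcohol, made by Luche reduction of the chalcone from paeonol and 4-hydroxybenzaldehyde.
3. The (E)-1,3-diarylpropene comes from reduction and dehydration of a dihydrochalcone, made by Friedel–Crafts acylation of 1,3-dimethoxybenzene with 3-(4-hydroxyphenyl)propanoic acid.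
4. Ring order: the four benzene rings are bought; the pyran ring is the only ring made, and it is made last.
5. The target is the all-trans (2R,3R,4R) chroman: 2-aryl and 4-styryl cis, the 3-benzyl group trans to both.

Assumption: the (R)-configured phosphoric acid is taken to shield the Re face of the methide carbon of the ortho-quinone methide; if the sense of induction is found to be the opposite, the (S)-acid is used with nothing else changed.

## Route

Step 1
Reactants: 1 paeonol [1-(2-hydroxy-4-methoxyphenyl)ethan-1-one]; 2 4-hydroxybenzaldehyde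
Product: 3 (E)-1-(2-hydroxy-4-methoxyphenyl)-3-(4-hydroxyphenyl)prop-2-en-1-one (2',4-dihydroxy-4'-methoxychalcone)
Conditions: KOH (50% aq, 6 equiv), EtOH, rt, 48 h; then 2 M HCl, 0 °C; recrystallise (EtOH/H2O)
Reagents that add atoms: none
Why: Claisen–Schmidt condensation: the enolate of 1 adds to the non-enolisable aldehyde 2 and E1cB loss of water gives the conjugated E-enone under thermodynamic control; no stereocentre is formed.

Step 2
Reactants: 3 (E)-2',4-dihydroxy-4'-methoxychalcone
Product: 4 rac-(E)-1-(2-hydroxy-4-methoxyphenyl)-3-(4-hydroxyphenyl)prop-2-en-1-ol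
Conditions: NaBH4 (3 equiv), CeCl3·7H2O (1.2 equiv), MeOH/THF 3:1, −20 → 0 °C, 30 min; pH 7 phosphate buffer; crude product used at once
Reagents that add atoms: none
Why: Luche reduction: the hard methoxyborohydride adds 1,2 to the cerium-activated carbonyl faster than conjugate reduction or base-induced flavanone closure; the carbinol centre is racemic, which does not matter because it becomes trigonal in step 5.

Step 3
Reactants: 5 1,3-dimethoxybenzene (3 equiv); 6 3-(4-hydroxyphenyl)propanoic acid
Product: 7 1-(2,4-dimethoxyphenyl)-3-(4-hydroxyphenyl)propan-1-one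
Conditions: polyphosphoric acid, 70 °C, 3 h; then ice-water
Reagents that add atoms: none
Why: Friedel–Crafts acylation: the activated acid attacks C4 of 5 (para to one methoxy group, ortho to the other), the excess of the far more nucleophilic 5 outcompetes self-acylation of the phenol ring of 6, and the product ketone is deactivated towards a second acylation.

Step 4
Reactants: 7 1-(2,4-dimethoxyphenyl)-3-(4-hydroxyphenyl)propan-1-one
Product: 9 (E)-4-[3-(2,4-dimethoxyphenyl)prop-2-en-1-yl]phenol, via benzylic alcohol 8 (not isolated)
Conditions: NaBH4 (1.5 equiv), MeOH, 0 °C → rt; aq NH4Cl, extract, solvent swap; then TsOH·H2O (2 mol %), toluene (0.02 M), 70 °C, 30 min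
Reagents that add atoms: none
Why: Borohydride reduction followed by E1 dehydration through the 2,4-dimethoxybenzylic cation; only C2 carries β-hydrogens, so the styrene forms as a single regioisomer with E geometry by thermodynamic control, and high dilution with little acid limits cationic dimerisation.

Step 5
Reactants: 4 rac-(E)-1-(2-hydroxy-4-methoxyphenyl)-3-(4-hydroxyphenyl)prop-2-en-1-ol; 9 (E)-4-[3-(2,4-dimethoxyphenyl)prop-2-en-1-yl]phenol (2.0 equiv)
Product: 11 caraganin C [(2R,3R,4R)-2-(2,4-dimethoxyphenyl)-3-(4-hydroxybenzyl)-4-[(E)-4-hydroxystyryl]-7-methoxychroman], via ortho-quinone methide 10 (not isolated)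
Conditions: (R)-3,3'-bis(2,4,6-triisopropylphenyl)-1,1'-binaphthyl-2,2'-diyl hydrogen phosphate [(R)-TRIP] (10 mol %), 4 Å MS, CH2Cl2, −20 °C; 4 added over 6 h by syringe pump; then −20 → 0 °C, 12 h; excess 9 recovered
Reagents that add atoms: none
Why: Proposed new method: the chiral phosphoric acid ionises the doubly activated allylic alcohol 4 with loss of water (taken up by the molecular sieves) to the hydrogen-bonded (E)-ortho-quinone methide 10, which undergoes an inverse-electron-demand oxa-[4+2] cycloaddition (hetero-Diels–Alder, asynchronous, C4–C3 bond first) with the electron-rich (E)-styrene 9, and only attack at the methide carbon next to ring A allows the phenol oxygen to close onto the 2,4-dimethoxybenzylic carbon; the phosphate pocket leaves the Si face of the methide carbon open (giving 4R), the endo placement of the 2,4-dimethoxyphenyl group gives 2,4-cis, and the E-alkene geometry gives 2,3-trans, so the all-equatorial (2R,3R,4R) chroman results, while reversible O1–C2 ionisation under the acid lets C2 settle to the trans isomer; slow addition of 4 into excess 9 suppresses self-dimerisation through the 2H-chromene valence isomer of 10; the closest known reaction type is the chiral phosphoric acid-catalysed [4+2] cycloaddition of ortho-quinone methides from ortho-hydroxybenzyl alcohols with styrenes and ortho-hydroxystyrenes, and the new elements are the ambident styryl-substituted methide, the lack of a hydrogen-bond donor next to the alkene and the three free phenols.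

## Compound list

1 | paeonol, 1-(2-hydroxy-4-methoxyphenyl)ethan-1-one | CC(=O)c1ccc(OC)cc1O | starting material
2 | 4-hydroxybenzaldehyde | O=Cc1ccc(O)cc1 | starting material
3 | (E)-1-(2-hydroxy-4-methoxyphenyl)-3-(4-hydroxyphenyl)prop-2-en-1-one | COc1ccc(C(=O)/C=C/c2ccc(O)cc2)c(O)c1 | intermediate
4 | rac-(E)-1-(2-hydroxy-4-methoxyphenyl)-3-(4-hydroxyphenyl)prop-2-en-1-ol | COc1ccc(C(O)/C=C/c2ccc(O)cc2)c(O)c1 | intermediate
5 | 1,3-dimethoxybenzene | COc1cccc(OC)c1 | starting material
6 | 3-(4-hydroxyphenyl)propanoic acid | OC(=O)CCc1ccc(O)cc1 | starting material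
7 | 1-(2,4-dimethoxyphenyl)-3-(4-hydroxyphenyl)propan-1-one | COc1ccc(C(=O)CCc2ccc(O)cc2)c(OC)c1 | intermediate
8 | rac-1-(2,4-dimethoxyphenyl)-3-(4-hydroxyphenyl)propan-1-ol | COc1ccc(C(O)CCc2ccc(O)cc2)c(OC)c1 | intermediate (not isolated)
9 | (E)-4-[3-(2,4-dimethoxyphenyl)prop-2-en-1-yl]phenol | COc1ccc(/C=C/Cc2ccc(O)cc2)c(OC)c1 | intermediate
10 | (6E)-6-[(2E)-3-(4-hydroxyphenyl)prop-2-en-1-ylidene]-3-methoxycyclohexa-2,4-dien-1-one | O=C1C=C(OC)C=C/C1=C\C=C\c1ccc(O)cc1 | intermediate (not isolated)
11 | caraganin C, (2R,3R,4R)-2-(2,4-dimethoxyphenyl)-3-(4-hydroxybenzyl)-4-[(E)-4-hydroxystyryl]-7-methoxychroman | COc1ccc2c(c1)O[C@@H](c1ccc(OC)cc1OC)[C@H](Cc1ccc(O)cc1)[C@H]2/C=C/c1ccc(O)cc1 | target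

## Step count and risks

Total step count: 5. Longest linear sequence: 3 steps (steps 1, 2, 5, or equally steps 3, 4, 5).

Most likely to fail, first: step 5. The enantioselectivity may be modest because the alkene has no hydrogen-bond donor next to it. The cation derived from 4 can also close to the 2H-chromene, transfer hydride, or be attacked at the carbon next to the 4-hydroxyphenyl ring. Fallback: starting from 4 and 9, the cycloaddition is run with an achiral acid (diphenyl phosphate, 5 mol %, 4 Å MS, CH2Cl2, 0 °C) under the same slow-addition regime, which gives the all-trans racemate, racemic caraganin C F1. The enantiomers are separated by preparative HPLC on an amylose tris(3,5-dimethylphenylcarbamate) phase, and the (2R,3R,4R) fraction, assigned by optical rotation and ECD against the natural product, is 11.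

Second: step 2. The allylic alcohol 4 may not survive isolation, since it loses water and closes to the 2H-chromene on traces of acid, and flavanone formation or 1,4-reduction may compete. Fallback: starting from 3, reduction with NaBH4 in THF/EtOH followed by an AcOH work-up is taken deliberately through 4 to the stable, chromatographable 2-(4-hydroxyphenyl)-7-methoxy-2H-chromene F2 (racemic). Under the conditions of step 5 the chiral acid protonates the ring oxygen of F2 and the C2–O bond opens (the reverse of the oxa-6π closure) to the same ortho-quinone methide 10, where the route is rejoined.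

Third: step 3. The free phenol of 6 may be O-acylated or oligomerise in polyphosphoric acid and depress the yield. Fallback: starting from 5, acetylation (AcCl, AlCl3, CH2Cl2, 0 °C) gives 1-(2,4-dimethoxyphenyl)ethan-1-one F3. Claisen–Schmidt condensation of F3 with 2 (KOH, EtOH, rt) gives (E)-1-(2,4-dimethoxyphenyl)-3-(4-hydroxyphenyl)prop-2-en-1-one F4. Hydrogenation of the alkene only (H2 1 atm, Pd/C 5 wt %, EtOAc, stopped after one equivalent) then gives 7.

## Further compounds

F1 | step 5 | racemic caraganin C (1:1 mixture of 11 and its (2S,3S,4S) enantiomer) | COc1ccc2c(c1)O[C@@H](c1ccc(OC)cc1OC)[C@H](Cc1ccc(O)cc1)[C@H]2/C=C/c1ccc(O)cc1.COc1ccc2c(c1)O[C@H](c1ccc(OC)cc1OC)[C@@H](Cc1ccc(O)cc1)[C@@H]2/C=C/c1ccc(O)cc1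
F2 | step 2 | rac-2-(4-hydroxyphenyl)-7-methoxy-2H-chromene | COc1ccc2C=CC(c3ccc(O)cc3)Oc2c1
F3 | step 3 | 1-(2,4-dimethoxyphenyl)ethan-1-one | CC(=O)c1ccc(OC)cc1OC
F4 | step 3 | (E)-1-(2,4-dimethoxyphenyl)-3-(4-hydroxyphenyl)prop-2-en-1-one | COc1ccc(C(=O)/C=C/c2ccc(O)cc2)c(OC)c1
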